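Positions use germacrane numbering: ring C1–C10, C11 = lactone α-carbon, C12 = lactone C=O, C13 = CH2OAc.

**Plan**

1. Retrosynthesis cuts, in order: the acetate and tiglate C–O bonds; the C1=C10 ring olefin (ring-closing metathesis); then, in one event, the furanone bonds O–C6 and C11–C12, which removes CO2 and unmasks an acyclic (3S,4S)-3,4-epoxy-5E-ene bearing a Z-alkenyl iodide at C11; last C5=C6 (Horner–Wadsworth–Emmons), giving an epoxy aldehyde and an iodo-allyl phosphonate.
2. Enabling feature: C6, the furanone γ-carbon, is allylic to C4=C5 and 1,4 to the oxygen on C3 (a 2-ene-1,4-dioxy array, the imprint of a syn-SN2′ opening of a 3,4-epoxide). C11 is a vinylic carbon held cis to C6 on the tetrasubstituted C7=C11 olefin, so a C11 carboxylate made from CO2 (C12 and both lactone oxygens) can close the five-membered ring onto C6.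
3. Forward: β-keto ester → Z-enol triflate → Z-alkenyl iodide → allyl phosphonate; propargyl alcohol → epoxy aldehyde; olefination joins the chain; carboxylation/Pd(0) lactonisation makes the furanone ring; metathesis then closes the ten-membered carbocycle; tiglate and acetate go on last.
4. Stereochemistry: C3 (and the sacrificial C4 centre) from Sharpless epoxidation; C6 by 1,3-chirality transfer (double inversion at Pd); 4E from the syn,syn-π-allyl; C7=C11 geometry from the chelated Z-enol triflate; 1(10)Z from ring strain in the metathesis.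
5. Helpers removed en route: the iodide at C11, the epoxide (temporary ring), the PMB ether on O13 and two terminal CH2 groups (lost as ethene).

Key step: step 13

Remark: the target SMILES is read as 3S,6R with a 1(10)Z and a 4E ring olefin and an (E)-2-methylbut-2-enoate (tiglate) on O3.

**Route**

Step 1
Reactants: 1 ethyl 4-chloro-3-oxobutanoate
Product: 2 ethyl 4-[(4-methoxybenzyl)oxy]-3-oxobutanoate
Conditions: 4-methoxybenzyl alcohol, NaH (2.2 equiv), THF, 0 °C → rt; aq. NH4Cl
Reagents that add atoms: 4-methoxybenzyl alcohol, COc1ccc(CO)cc1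
Why: Williamson etherification: the β-keto ester is masked as its sodium enolate while the alkoxide displaces the primary γ-chloride, the usual entry to 4-alkoxyacetoacetates.

Step 2
Reactants: 2 ethyl 4-[(4-methoxybenzyl)oxy]-3-oxobutanoate; 3 4-bromo-2-methylbut-1-ene
Product: 4 ethyl 2-{[(4-methoxybenzyl)oxy]acetyl}-5-methylhex-5-enoate (racemic)
Conditions: NaH (1.05 equiv), NaI (cat.), DMF, 0 → 60 °C
Reagents that add atoms: none
Why: acetoacetic ester alkylation: the doubly stabilised enolate is C-alkylated by the primary halide at the carbon between the two carbonyls (future C7), and the new stereocentre is erased in the next step.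

Step 3
Reactants: 4 ethyl 2-{[(4-methoxybenzyl)oxy]acetyl}-5-methylhex-5-enoate
Product: 5 ethyl (2Z)-4-[(4-methoxybenzyl)oxy]-2-(3-methylbut-3-en-1-yl)-3-{[(trifluoromethyl)sulfonyl]oxy}but-2-enoate
Conditions: Tf2O, sat. aq. LiOH, toluene, 5 °C
Reagents that add atoms: trifluoromethanesulfonic anhydride, O=S(=O)(OS(=O)(=O)C(F)(F)F)C(F)(F)F
Why: stereoselective enol triflate formation of a β-keto ester: O-sulfonylation of the lithium-chelated enolate should place the triflate cis to the ester, which fixes the C7=C11 geometry (C6 cis to the future carboxyl carbon, C8 cis to C13).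

Step 4
Reactants: 5 ethyl (2Z)-4-[(4-methoxybenzyl)oxy]-2-(3-methylbut-3-en-1-yl)-3-{[(trifluoromethyl)sulfonyl]oxy}but-2-enoate
Product: 6 ethyl (2Z)-4-[(4-methoxybenzyl)oxy]-2-(3-methylbut-3-en-1-yl)-3-(trimethylstannyl)but-2-enoate
Conditions: Me3SnSnMe3, Pd(PPh3)4 (5 mol %), LiCl, THF, 65 °C
Reagents that add atoms: hexamethylditin, C[Sn](C)(C)[Sn](C)(C)C
Why: Pd(0)-catalysed stannylation of an enol triflate (Stille-type coupling with a distannane) proceeds with retention of olefin geometry and tolerates the ester, the PMB ether and the isolated olefin.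

Step 5
Reactants: 6 ethyl (2Z)-4-[(4-methoxybenzyl)oxy]-2-(3-methylbut-3-en-1-yl)-3-(trimethylstannyl)but-2-enoate
Product: 7 ethyl (2Z)-3-iodo-4-[(4-methoxybenzyl)oxy]-2-(3-methylbut-3-en-1-yl)but-2-enoate
Conditions: I2, CH2Cl2, 0 °C
Reagents that add atoms: iodine, II
Why: ipso-iododestannylation of an alkenylstannane is fast and stereoretentive, so the iodide should inherit the Z geometry.

Step 6
Reactants: 7 ethyl (2Z)-3-iodo-4-[(4-methoxybenzyl)oxy]-2-(3-methylbut-3-en-1-yl)but-2-enoate
Product: 8 (2Z)-3-iodo-4-[(4-methoxybenzyl)oxy]-2-(3-methylbut-3-en-1-yl)but-2-en-1-ol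
Conditions: DIBAL-H (2.5 equiv), CH2Cl2, −78 °C; Rochelle salt
Reagents that add atoms: none
Why: 1,2-reduction of an α,β-unsaturated ester to the allylic alcohol with DIBAL-H leaves the alkenyl iodide and the olefin geometry untouched.

Step 7
Reactants: 8 (2Z)-3-iodo-4-[(4-methoxybenzyl)oxy]-2-(3-methylbut-3-en-1-yl)but-2-en-1-ol
Product: 9 1-({[(2Z)-4-bromo-2-iodo-3-(3-methylbut-3-en-1-yl)but-2-en-1-yl]oxy}methyl)-4-methoxybenzene
Conditions: CBr4, PPh3, CH2Cl2, 0 °C
Reagents that add atoms: tetrabromomethane, BrC(Br)(Br)Br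
Why: Appel bromination of a primary allylic alcohol is an SN2 process that should not disturb the tetrasubstituted olefin.

Step 8
Reactants: 9 1-({[(2Z)-4-bromo-2-iodo-3-(3-methylbut-3-en-1-yl)but-2-en-1-yl]oxy}methyl)-4-methoxybenzene
Product: 10 diethyl [(2Z)-3-iodo-4-[(4-methoxybenzyl)oxy]-2-(3-methylbut-3-en-1-yl)but-2-en-1-yl]phosphonate
Conditions: P(OEt)3 (neat), 100 °C
Reagents that add atoms: triethyl phosphite, CCOP(OCC)OCC
Why: Michaelis–Arbuzov reaction of the allylic bromide; the alkenyl iodide is inert to phosphite without a transition metal.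

Step 9
Reactants: 11 prop-2-yn-1-ol
Product: 13 (2E)-2-methylhexa-2,5-dien-1-ol, via alkenylalane 12 (not isolated)
Conditions: AlMe3 (3 equiv), Cp2ZrCl2 (25 mol %), CH2Cl2, 0 °C → rt; then allyl bromide, Pd(PPh3)4 (3 mol %), THF, rt
Reagents that add atoms: trimethylaluminium, C[Al](C)C; allyl bromide, C=CCBr
Why: Negishi zirconium-catalysed syn-carboalumination puts methyl on the internal and aluminium on the terminal alkyne carbon, and Pd-catalysed allylation of the alkenylalane with retention should give the E-trisubstituted skipped diene.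

Step 10
Reactants: 13 (2E)-2-methylhexa-2,5-dien-1-ol
Product: 14 [(2S,3S)-2-methyl-3-(prop-2-en-1-yl)oxiran-2-yl]methanol
Conditions: Ti(OiPr)4 (10 mol %), L-(+)-diethyl tartrate (12 mol %), t-BuOOH, 4 Å MS, CH2Cl2, −20 °C
Reagents that add atoms: tert-butyl hydroperoxide, CC(C)(C)OO
Why: Sharpless asymmetric epoxidation epoxidises only the allylic-alcohol olefin, and the L-(+)-tartrate catalyst should deliver oxygen to the face that gives the (2S,3S)-epoxide, which sets C3 (S) and the temporary C4 centre.

Step 11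
Reactants: 14 [(2S,3S)-2-methyl-3-(prop-2-en-1-yl)oxiran-2-yl]methanol
Product: 15 (2R,3S)-2-methyl-3-(prop-2-en-1-yl)oxirane-2-carbaldehyde
Conditions: Dess–Martin periodinane, pyridine, CH2Cl2, 0 °C → rt
Reagents that add atoms: none
Why: Dess–Martin oxidation of a 2,3-epoxy alcohol gives the epoxy aldehyde under near-neutral conditions, and the quaternary α-carbon cannot epimerise (the descriptor changes only through CIP priorities).

Step 12
Reactants: 10 diethyl [(2Z)-3-iodo-4-[(4-methoxybenzyl)oxy]-2-(3-methylbut-3-en-1-yl)but-2-en-1-yl]phosphonate; 15 (2R,3S)-2-methyl-3-(prop-2-en-1-yl)oxirane-2-carbaldehyde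
Product: 16 (2S,3S)-2-[(1E,3Z)-4-iodo-5-[(4-methoxybenzyl)oxy]-3-(3-methylbut-3-en-1-yl)penta-1,3-dien-1-yl]-2-methyl-3-(prop-2-en-1-yl)oxirane
Conditions: NaHMDS, THF, −78 → 0 °C
Reagents that add atoms: none
Why: Horner–Wadsworth–Emmons olefination with an allylic phosphonate: the carbanion adds through its α-carbon (the γ-carbon is fully substituted) and syn-elimination of phosphate should give the E C5=C6 olefin, while the amide base spares iodide and epoxide.

Step 13
Reactants: 16 (2S,3S)-2-[(1E,3Z)-4-iodo-5-[(4-methoxybenzyl)oxy]-3-(3-methylbut-3-en-1-yl)penta-1,3-dien-1-yl]-2-methyl-3-(prop-2-en-1-yl)oxirane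
Product: 19 (5R)-5-[(1E,3S)-3-hydroxy-2-methylhexa-1,5-dien-1-yl]-3-{[(4-methoxybenzyl)oxy]methyl}-4-(3-methylbut-3-en-1-yl)furan-2(5H)-one, via alkenyllithium 17 (not isolated), via lithium carboxylate 18 (not isolated)
Conditions: t-BuLi (2.1 equiv), Et2O, −78 °C; CO2 (g), −78 °C, then Ar purge; AcOH (1.0 equiv), Pd(PPh3)4 (5 mol %), THF, −78 °C → rt
Reagents that add atoms: carbon dioxide, O=C=O
Why: Iodine–lithium exchange with retention gives the configurationally stable alkenyllithium 17, whose C11–Li bond adds to CO2 and forms the C11–C12 bond (carboxylation of an organolithium), leaving the carboxylate of 18 cis to C6 on the C7=C11 olefin. Pd(0) then ionises the C4–O bond of the 3,4-epoxy-5-ene anti to oxygen to a syn,syn-π-allyl complex over C4–C6, and the tethered carboxylate oxygen attacks C6 on the face opposite palladium, which forms the O–C6 bond; the closest known reaction type is the Pd(0)-catalysed syn-1,4-addition of carboxylic acids to vinyl epoxides (Tsuji–Trost allylic substitution). The furanone ring closes by a 5-exo allylic substitution at the distal allyl terminus, since attack at C4 would give a seven-membered ring. C6 is set as R by 1,3-chirality transfer from the C4–O bond through double inversion (net syn-SN2′), C3 is carried unchanged from the epoxide and is released as the free alcohol, and the 4E olefin follows from the W-shaped allyl in which the larger C3 substituent is syn and the methyl anti. The step needs distal capture, which the five-membered ring and the cis placing of carboxylate and C6 secure, and it needs the organolithium to spare the epoxide and the allylic PMB ether, which the fast exchange at −78 °C and the E geometry of C5=C6 (C11 cannot reach C4) secure. CO2 is purged before palladium is added, so the liberated alkoxide is protonated by acetic acid and not carboxylated.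

Step 14
Reactants: 19 (5R)-5-[(1E,3S)-3-hydroxy-2-methylhexa-1,5-dien-1-yl]-3-{[(4-methoxybenzyl)oxy]methyl}-4-(3-methylbut-3-en-1-yl)furan-2(5H)-one
Product: 20 (3S,6R)-3-hydroxy-13-[(4-methoxybenzyl)oxy]germacra-1(10)Z,4E,7(11)-trien-12,6-olide
Conditions: Hoveyda–Grubbs II (10 mol %), CH2Cl2 (1 mM), 40 °C
Reagents that add atoms: none
Why: ring-closing metathesis: the ruthenium alkylidene forms at the monosubstituted C1 olefin and closes onto the 1,1-disubstituted C10 olefin with loss of ethene, and the ten-membered ring that already holds the 4E olefin should favour the less strained Z geometry at C1=C10.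

Step 15
Reactants: 20 (3S,6R)-3-hydroxy-13-[(4-methoxybenzyl)oxy]germacra-1(10)Z,4E,7(11)-trien-12,6-olide
Product: 21 (3S,6R)-13-[(4-methoxybenzyl)oxy]-3-(tigloyloxy)germacra-1(10)Z,4E,7(11)-trien-12,6-olide
Conditions: tigloyl chloride, pyridine, DMAP (cat.), CH2Cl2, 0 °C → rt
Reagents that add atoms: (2E)-2-methylbut-2-enoyl chloride (tigloyl chloride), C/C=C(\C)C(Cl)=O
Why: DMAP-catalysed acylation of the secondary allylic alcohol with the acid chloride proceeds with retention at C3 and keeps the E geometry of the tiglate.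

Step 16
Reactants: 21 (3S,6R)-13-[(4-methoxybenzyl)oxy]-3-(tigloyloxy)germacra-1(10)Z,4E,7(11)-trien-12,6-olide
Product: 22 (3S,6R)-13-hydroxy-3-(tigloyloxy)germacra-1(10)Z,4E,7(11)-trien-12,6-olide
Conditions: DDQ, CH2Cl2/pH 7 buffer (10:1), 0 °C → rt
Reagents that add atoms: none
Why: oxidative cleavage of a PMB ether by DDQ is selective for the electron-rich benzyl ether and should spare the esters, the lactone and the unactivated olefins.

Step 17
Reactants: 22 (3S,6R)-13-hydroxy-3-(tigloyloxy)germacra-1(10)Z,4E,7(11)-trien-12,6-olide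
Product: 23 (3S,6R)-13-acetoxy-3-(tigloyloxy)germacra-1(10)Z,4E,7(11)-trien-12,6-olide
Conditions: Ac2O, pyridine, DMAP (cat.), CH2Cl2, 0 °C
Reagents that add atoms: acetic anhydride, CC(=O)OC(C)=O
Why: standard acetylation of the primary allylic alcohol under mild base should complete the target without touching C6.

**Compound list**

1 | ethyl 4-chloro-3-oxobutanoate | CCOC(=O)CC(=O)CCl | starting material
2 | ethyl 4-[(4-methoxybenzyl)oxy]-3-oxobutanoate | CCOC(=O)CC(=O)COCc1ccc(OC)cc1 | intermediate
3 | 4-bromo-2-methylbut-1-ene | C=C(C)CCBr | starting material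
4 | ethyl 2-{[(4-methoxybenzyl)oxy]acetyl}-5-methylhex-5-enoate (racemic) | CCOC(=O)C(CCC(C)=C)C(=O)COCc1ccc(OC)cc1 | intermediate
5 | ethyl (2Z)-4-[(4-methoxybenzyl)oxy]-2-(3-methylbut-3-en-1-yl)-3-{[(trifluoromethyl)sulfonyl]oxy}but-2-enoate | C=C(C)CC/C(C(=O)OCC)=C(/OS(=O)(=O)C(F)(F)F)COCc1ccc(OC)cc1 | intermediate
6 | ethyl (2Z)-4-[(4-methoxybenzyl)oxy]-2-(3-methylbut-3-en-1-yl)-3-(trimethylstannyl)but-2-enoate | C=C(C)CC/C(C(=O)OCC)=C(/[Sn](C)(C)C)COCc1ccc(OC)cc1 | intermediate
7 | ethyl (2Z)-3-iodo-4-[(4-methoxybenzyl)oxy]-2-(3-methylbut-3-en-1-yl)but-2-enoate | C=C(C)CC/C(C(=O)OCC)=C(/I)COCc1ccc(OC)cc1 | intermediate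
8 | (2Z)-3-iodo-4-[(4-methoxybenzyl)oxy]-2-(3-methylbut-3-en-1-yl)but-2-en-1-ol | C=C(C)CC/C(CO)=C(/I)COCc1ccc(OC)cc1 | intermediate
9 | 1-({[(2Z)-4-bromo-2-iodo-3-(3-methylbut-3-en-1-yl)but-2-en-1-yl]oxy}methyl)-4-methoxybenzene | C=C(C)CC/C(CBr)=C(/I)COCc1ccc(OC)cc1 | intermediate
10 | diethyl [(2Z)-3-iodo-4-[(4-methoxybenzyl)oxy]-2-(3-methylbut-3-en-1-yl)but-2-en-1-yl]phosphonate | C=C(C)CC/C(CP(=O)(OCC)OCC)=C(/I)COCc1ccc(OC)cc1 | intermediate
11 | prop-2-yn-1-ol | C#CCO | starting material
12 | [(1E)-3-(dimethylalumanyloxy)-2-methylprop-1-en-1-yl]dimethylalane (alkenylalane, not isolated) | C[Al](C)/C=C(\C)CO[Al](C)C | intermediate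
13 | (2E)-2-methylhexa-2,5-dien-1-ol | OC/C(C)=C/CC=C | intermediate
14 | [(2S,3S)-2-methyl-3-(prop-2-en-1-yl)oxiran-2-yl]methanol | OC[C@]1(C)O[C@H]1CC=C | intermediate
15 | (2R,3S)-2-methyl-3-(prop-2-en-1-yl)oxirane-2-carbaldehyde | O=C[C@]1(C)O[C@H]1CC=C | intermediate
16 | (2S,3S)-2-[(1E,3Z)-4-iodo-5-[(4-methoxybenzyl)oxy]-3-(3-methylbut-3-en-1-yl)penta-1,3-dien-1-yl]-2-methyl-3-(prop-2-en-1-yl)oxirane | C=C(C)CC/C(=C(/I)COCc1ccc(OC)cc1)/C=C/[C@]1(C)O[C@H]1CC=C | intermediate
17 | alkenyllithium from 16 (Li in place of I, not isolated) | C=C(C)CC/C(=C(/[Li])COCc1ccc(OC)cc1)/C=C/[C@]1(C)O[C@H]1CC=C | intermediate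
18 | lithium (2Z,4E)-2-{[(4-methoxybenzyl)oxy]methyl}-3-(3-methylbut-3-en-1-yl)-5-[(2S,3S)-2-methyl-3-(prop-2-en-1-yl)oxiran-2-yl]penta-2,4-dienoate (not isolated) | C=C(C)CC/C(=C(/C(=O)[O-])COCc1ccc(OC)cc1)/C=C/[C@]1(C)O[C@H]1CC=C.[Li+] | intermediate
19 | (5R)-5-[(1E,3S)-3-hydroxy-2-methylhexa-1,5-dien-1-yl]-3-{[(4-methoxybenzyl)oxy]methyl}-4-(3-methylbut-3-en-1-yl)furan-2(5H)-one | C=CC[C@H](O)/C(C)=C/[C@H]1OC(=O)C(COCc2ccc(OC)cc2)=C1CCC(C)=C | intermediate
20 | (3S,6R)-3-hydroxy-13-[(4-methoxybenzyl)oxy]germacra-1(10)Z,4E,7(11)-trien-12,6-olide | O[C@H]1C/C=C(/C)CCC2=C(COCc3ccc(OC)cc3)C(=O)O[C@@H]2/C=C/1C | intermediate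
21 | (3S,6R)-13-[(4-methoxybenzyl)oxy]-3-(tigloyloxy)germacra-1(10)Z,4E,7(11)-trien-12,6-olide | C/C=C(\C)C(=O)O[C@H]1C/C=C(/C)CCC2=C(COCc3ccc(OC)cc3)C(=O)O[C@@H]2/C=C/1C | intermediate
22 | (3S,6R)-13-hydroxy-3-(tigloyloxy)germacra-1(10)Z,4E,7(11)-trien-12,6-olide | C/C=C(\C)C(=O)O[C@H]1C/C=C(/C)CCC2=C(CO)C(=O)O[C@@H]2/C=C/1C | intermediate
23 | (3S,6R)-13-acetoxy-3-(tigloyloxy)germacra-1(10)Z,4E,7(11)-trien-12,6-olide | C/C=C(\C)C(=O)O[C@H]1C/C=C(/C)CCC2=C(COC(C)=O)C(=O)O[C@@H]2/C=C/1C | target

**Count and risks**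

Total step count: 17. Longest linear sequence: 14 steps (steps 1–8 and 12–17).

Steps most likely to fail:

1. Step 13. The wanted distal 5-exo capture of the π-allyl by the carboxylate may lose to palladium-induced isomerisation of the vinyl epoxide to a dienol or enone, to capture at C4, or to carboxylation of the alkoxide by residual CO2. Syn/anti equilibration of the π-allyl, or re-ionisation of the allylic lactone, may erode the C6 configuration or the 4E geometry. The organolithium may also eliminate the PMB-oxide or attack the epoxide before it is carboxylated. Fallback, from 16 back to 19: the exchange/carboxylation is run as in step 13 but worked up cold with phosphate buffer, to isolate the (2Z,4E)-dienoic acid F1 with the epoxide intact. Iodolactonisation (I2, NaHCO3, MeCN, 0 °C) should then close the furanone by 5-exo attack of the carboxylate oxygen on C6 of the activated C5=C6 olefin and give the iodolactone F2 (anti addition, O at C6 and I at C5). Zinc dust (THF/aq. NH4Cl) should open the β-iodo epoxide reductively to the 4E allylic alcohol 19. The two anti events add up to the same net syn-SN2′ relationship as the palladium route, but the C6 configuration then rests on the facial bias of the epoxide in the iodolactonisation, so the diastereomers of F2 would be separated before the zinc step.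

2. Step 14. Intermolecular metathesis of the monosubstituted olefin (oligomers) may outrun closure of the strained ten-membered ring, closure may give the E ring olefin, and the C10 alkylidene may instead close a six-membered ring onto the C4=C5 olefin; heating invites Cope rearrangement of the 1,5-diene. Fallback, from 19 back to 20: Dess–Martin oxidation gives the enone F3, in which C3 is trigonal and the C4=C5 olefin is electron-poor and no longer a metathesis partner. Ring-closing metathesis under the conditions of step 14 should give the macrocyclic enone F4, and Corey–Bakshi–Shibata reduction with the (R)-methyl oxazaborolidine and catecholborane should return the 3S alcohol 20 under reagent control.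

3. Step 12. The phosphonate carbanion is delocalised into the iodo-olefin, which may scramble the C7=C11 geometry; E selectivity at C5=C6 may be incomplete; the α,α-disubstituted epoxy aldehyde may decompose under base. Fallback, from 8 and 13 back to 16, with the polarity reversed and the epoxide introduced last: MnO2 oxidation of 8 gives the enal F5; 13 is converted in one flask (ZnI2, P(OEt)3, THF, reflux) into the dienyl phosphonate F6. Horner–Wadsworth–Emmons reaction of F6 (NaHMDS) with F5 should give the triene F7, whose carbanion precursor is no longer conjugated to the iodo-olefin. Shi epoxidation of the electron-richest trisubstituted C3=C4 olefin with the L-fructose-derived ketone (the enantiomer of the usual D-fructose catalyst), Oxone and K2CO3 should then give 16.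

Further compounds
F1 | step 13 | (2Z,4E)-2-{[(4-methoxybenzyl)oxy]methyl}-3-(3-methylbut-3-en-1-yl)-5-[(2S,3S)-2-methyl-3-(prop-2-en-1-yl)oxiran-2-yl]penta-2,4-dienoic acid | C=C(C)CC/C(=C(/C(=O)O)COCc1ccc(OC)cc1)/C=C/[C@]1(C)O[C@H]1CC=C
F2 | step 13 | (5S)-5-{(S)-iodo[(2R,3S)-2-methyl-3-(prop-2-en-1-yl)oxiran-2-yl]methyl}-3-{[(4-methoxybenzyl)oxy]methyl}-4-(3-methylbut-3-en-1-yl)furan-2(5H)-one | C=CC[C@@H]1O[C@@]1(C)[C@@H](I)[C@H]2OC(=O)C(COCc3ccc(OC)cc3)=C2CCC(C)=C
F3 | step 14 | (5R)-5-[(1E)-2-methyl-3-oxohexa-1,5-dien-1-yl]-3-{[(4-methoxybenzyl)oxy]methyl}-4-(3-methylbut-3-en-1-yl)furan-2(5H)-one | C=CCC(=O)/C(C)=C/[C@H]1OC(=O)C(COCc2ccc(OC)cc2)=C1CCC(C)=C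
F4 | step 14 | (6R)-13-[(4-methoxybenzyl)oxy]-3-oxogermacra-1(10)Z,4E,7(11)-trien-12,6-olide | O=C1C/C=C(/C)CCC2=C(COCc3ccc(OC)cc3)C(=O)O[C@@H]2/C=C/1C
F5 | step 12 | (2Z)-3-iodo-4-[(4-methoxybenzyl)oxy]-2-(3-methylbut-3-en-1-yl)but-2-enal | C=C(C)CC/C(C=O)=C(/I)COCc1ccc(OC)cc1
F6 | step 12 | diethyl [(2E)-2-methylhexa-2,5-dien-1-yl]phosphonate | CCOP(=O)(C/C(C)=C/CC=C)OCC
F7 | step 12 | 1-({[(2Z,4E,6E)-2-iodo-6-methyl-3-(3-methylbut-3-en-1-yl)deca-2,4,6,9-tetraen-1-yl]oxy}methyl)-4-methoxybenzene | C=C(C)CC/C(=C(/I)COCc1ccc(OC)cc1)/C=C/C(C)=C/CC=C
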